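Count turnovers. One turnover here means one product made per catalyst charged, so a flask's need, its charge of substrate over its charge of free catalyst, is the number of turnovers that full conversion takes.

in all of them: free catalyst 0.0130 M

|  | substrate | time |
|---|---|---|
| Wednesday's | 0.250 M |  |
| Tuesday's | 0.150 M |  |
| Monday's | 0.120 M |  |
| Thursday's | 0.620 M | 53 min |

| Wednesday's run: time / min | Wednesday's run: [product] / M | Tuesday's run: time / min | Tuesday's run: [product] / M | Monday's run: time / min | Monday's run: [product] / M |
|---|---|---|---|---|---|
| 3.0 | 0.0152 | 3.0 | 0.0220 | 3.0 | 0.0282 |
| 9.1 | 0.0433 | 9.1 | 0.0605 | 9.1 | 0.0687 |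
| 17 | 0.0604 | 17 | 0.0962 | 17 | 0.1008 |
| 28 | 0.0790 | 28 | 0.1215 | 28 | 0.1164 |
| 40 | 0.0877 | 40 | 0.1340 | 40 | 0.1195 |
| 53 | 0.0914 | 53 | 0.1427 | 53 | 0.1193 |

(each reading ± 0.001 M)

- Overall: substrate -> product, with free catalyst as catalyst.
- Constant volume, constant temperature.
- The analysis sees a species whether free or bound.
- An order is taken over about fifteen percent of the charge, up and down.

- apparent order in [substrate] of the starting rate, round the charge of the Wednesday's run (the rate where two percent of its substrate have turned into product) (one fixed amount of product, the same in the runs compared)
- product in the Thursday's run at 53 min, as a share of the substrate charged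

I turn the question round. For Thursday's flask to convert its whole charge, its catalyst has to deliver 47.7 turnovers, so I ask what the earlier runs offer.

By its last reading, Wednesday's flask stands short of its need of 19.2 turnovers: c(product) reads 0.0914 M, which is 7.03 turnovers, with 0.159 M of substrate unconverted.

The first readings of Monday's and Wednesday's flasks give an apparent order of −0.842 across these two charges, so between them the early rate falls nearly as one over the charge. I assume that the catalyst's working life stays the same as the charge rises. Turnovers times charge then stay fixed, and Wednesday's last reading gives 1.76 M, which I call the turnover budget.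

Divided by Thursday's charge, the budget allows 2.83 turnovers, so my reckoning gives 5.93% of the charge as product. Thursday's need is greater than this allowance by a factor of 16.9, and that is how far the flask stands from the opposite outcome.

The forecast gives −0.87 and 3%, on the ground that “substrate inhibits strongly”. Its share is lower than mine.

The flask gives an order of −0.92 and a share of 5.79%.

    free catalyst + substrate ⇌ catalyst-substrate complex, settled at all times (42.90 M⁻¹)
    catalyst-substrate complex + free catalyst → product + 2 free catalyst (420.0 M⁻¹ min⁻¹)
    free catalyst + product ⇌ catalyst-product complex, settled at all times (15.50 M⁻¹)
    free catalyst + substrate → spent catalyst + substrate (1.542 M⁻¹ min⁻¹)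

In Thursday's flask, the step to product and the step to spent catalyst run side by side while c(substrate), bound form counted, goes from 0.620 M to 0.584 M. At 53 min Thursday's flask holds 0.0359 M of product, which is 2.76 turnovers of the 47.7 needed. In Tuesday's flask, the budget allows 11.7 turnovers against a need of 11.5, and its last reading stands at 11.0.

(The runs were computed with constants of no real substance; the scatter is artificial.)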